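**Abbreviations:** TBS = tert-butyldimethylsilyl, TES = triethylsilyl, TMS = trimethylsilyl, TBDPS = tert-butyldiphenylsilyl, PMB = 4-methoxybenzyl, MOM = methoxymethyl. Locants C1–C15 are those of germacrane: ring C1–C10, C1=C10 bearing C14, C4=C5 bearing C15, lactone C6–O–C12(=O)–C11(=C13)–C7.

## The problem

The target is a ten-membered carbocycle with two cis-in-ring trisubstituted alkenes, C1=C10 (carrying the C14 hydroxymethyl group) and C4=C5 (carrying the C15 methyl group), trans-fused at C6/C7 to an α-methylene-γ-butyrolactone. Four contiguous stereocentres, C6–C9 (6R,7S,8S,9S), lie on one flank of the ring. C8 can be bought as a hydroxy acid carbon, can set C7 by anti alkylation and C9 by chelation, and C7 can then steer an addition to C6. O8 and O9 carry different acyl groups (isobutyrate and 2-hydroxyisobutyrate), so the two secondary hydroxyls must be distinguishable from the moment they exist, while the C14 and tertiary hydroxyls must end free. The exo-methylene lactone (a Michael acceptor), the allylic C9 ester and C14 alcohol (ionisation, acyl shift) and the cyclodeca-1,5-diene (transannular reactions) will not survive strong base, nucleophiles or strong acid, so they must appear late. Closing a ten-membered ring by C–C bond formation is costly. The way round is the C1=C10 alkene with C14 at the ester level: it is what an α-sulfonyl ester with sulfur between C1 and C10 gives on loss of SO2. The ring can therefore be closed one atom larger through sulfur and then contracted.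

## Retrosynthesis

**57 ⇐ 56 ⇐ 55 ⇐ 53 ⇐ 52 ⇐ 51.** The last bonds cut are the ester C–O bonds at O9 and O8 and the O–Si bonds at O14 and the tertiary hydroxyl. Neither ester would survive the hydride and enolate steps before them. A cut to a free 8,9-diol was set aside because nothing predicts which hydroxyl of a trans-diol on this ring acylates first. Instead O8 (PMB ether) and O9 (MOM ether) are freed one at a time from α-methylene lactone 51. The forward steps must cleave a benzyl-type ether and an acetal ether beside a Michael acceptor and an allylic silyl ether.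

**51 ⇐ 47 ⇐ 45 ⇐ 44 ⇐ 43 ⇐ 42.** C13 is removed (methylenation of lactone 47), the O6–C12 bond is opened to 1,4-diol 45, and C14 is taken back to the ester of 42. A diol is preferred to a C12 acid because it tolerates the hydride reduction at C14 that has to come first. O8 must stay blocked so that only O6 can capture C12; O8 is also γ to C12.

**42 ⇐ 39 (key).** The C1=C10 alkene is replaced by C1–SO2–C10. Against C–C closures of the ten-membered ring at C5–C6 or C8–C9, this puts the ring closure on a C–S bond in a ring one atom larger and lets the ring set the alkene geometry. The C14 ester marks C10 as the only site acidic enough to be halogenated. Sulfone 39 contains no trisubstituted C1=C10 alkene that would have to be made stereoselectively. The forward reaction must chlorinate at C10 only, form the carbanion at C1 and deliver the cis-in-ring alkene.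

**39 ⇐ 38 ⇐ 36 ⇐ 34.** Both C–S bonds are cut. The ring is closed at S–C1, an unhindered primary carbon, by the C10 thiolate. The crowded S–C10 bond is made beforehand between two molecules, on the triflate of α-hydroxy ester 34. Closing at C10 instead would ask a macrocyclisation to succeed at the most hindered carbon. 34 is an open chain with all four stereocentres in place.

**34 ⇐ 33 ⇐ 32 ⇐ 31 + 13.** The C9–C10 bond is cut as an aldol between α-alkoxy aldehyde 31 and glycolate ketene acetal 13 (from methyl glycolate 10 through 11). One bond brings in C10 with an oxygen that becomes the leaving group, C14 as the activating ester, and C9 set by chelation to the O8 ether. O8 (PMB) and O9 (free, then MOM) are different from birth. Ether groups are used at O9 rather than a silyl or acyl group because an alkoxide is the poorest leaving group β to the later C10 anion.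

**31 ⇐ 30 ⇐ 29 ⇐ 28 ⇐ 25 + 9.** The C5–C6 bond is cut between alkenyllithium 26 (from iodide 9) and lactol 25. The lactol releases the C6 aldehyde and the C12 alkoxide together, so the addition gives the 6,12-diol 28 that is needed again for the lactone. The existing C7 centre controls C6 in an open chain, where the outcome can be checked and corrected. The benzylidene acetal of 29 is then opened to put PMB on O8 and free C9 for oxidation.

**25 ⇐ 24 ⇐ 21 ⇐ 20 ⇐ 19 ⇐ 17.** Lactone 24 comes from dimethyl (S)-malate 17: C8 is the malate carbinol, C7 is set by anti allylation (19), the C9 ester is reduced selectively under direction by the hydroxyl (20), the diol is tied as the benzylidene acetal (21), and ozonolysis with reduction shortens the allyl group to C11–C12 and closes the lactone. Malate supplies C6–C9 with two of the four stereocentres fixed or directly controlled.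

**9 ⇐ 8 ⇐ 7 ⇐ 2 + 3; 16 ⇐ 15 ⇐ 14.** The Z-alkenyl iodide comes from syn-carbocupration of propyne 3 with the organocopper from bromide 2 (from 3-bromopropan-1-ol 1), which fixes the C4=C5 geometry at the start. The protected acid chloride 16 comes from 2-hydroxy-2-methylpropanoic acid 14.

## Roads not taken

**Alternative 1:** The lactone bonds O6–C12 and C11–C12 are cut, with C12 coming from carbon monoxide, and the exo-methylene is traced to a terminal alkyne. In the forward step PdCl2 with SnCl2 and PPh3 under CO would convert ethynyl carbinol A2 (ten-membered ring, C6 hydroxyl, C7 ethynyl, both esters in place) into the bis-silyl ether A1 of the target. A divalent palladium alkoxycarbonyl adds across the alkyne and protonolysis leaves C11=C13.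

- Merits: lactone and methylene arise in one neutral step at the very end, no lactone enolate is needed, and both acyl groups can be attached earlier on a simpler intermediate. In this respect it is better than the chosen plan, which spends five steps after methylenation on O8 and O9.
- Weak points: it does nothing for the ten-membered ring, which still needs its own macrocyclisation. A C7 ethynyl group trans to O6 has to be set and carried. The Lewis-acidic tin salt and any zerovalent palladium formed under CO threaten the allylic C9 ester (allylpalladium formation) and the 1,5-diene (hydropalladation, isomerisation).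
- Comparison: the chosen plan sets against the shorter endgame a ring construction that is settled, and a lactone made by a plain diol oxidation before any sensitive ester is present.

**Alternative 2:** The C5–C6 bond and the lactone O6–C12 bond are cut. CrCl2 with catalytic NiCl2 would turn the Z-alkenyl iodide of open-chain aldehyde ester A4 into an alkenyl divalent-chromium species that adds to the C6 aldehyde and closes the ten-membered ring. The C6 alkoxide then lactonises onto the C12 methyl ester to give A3.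

- Merits: the conditions are neutral and chemoselective, C6 and the lactone are formed in one flask, no sulfur or oxidation-level changes at C14 are needed, and the route is shorter than the chosen one.
- Weak points: the strained cis,cis-cyclodecadiene is closed directly by a C–C bond at high dilution. The C6 configuration is decided inside a macrocyclic transition state that cannot be predicted, and a 6,7-cis product would lactonise as well. C7, α to the aldehyde, can epimerise. The cis trisubstituted C1=C10 unit must first be made in open-chain form.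
- Comparison: step count favours this road. The chosen plan sets against it a C6 centre made in an open chain under Felkin–Anh control, a ring closure through a long C–S bond in an eleven-membered ring, and a C1=C10 geometry imposed by the ring.

**Alternative 3:** The C8–C9 bond is cut. Low-valent titanium from TiCl3(DME)1.5 and Zn–Cu couple would couple the C8 aldehyde and the C9 enal carbonyl of lactone dialdehyde A6, closing the ring and giving both hydroxyls of diol A5.

- Merits: ring and diol form together, and A6 carries only the C6 and C7 centres, so the precursor is short.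
- Weak points: two stereocentres are created in the ring closure and only one of four diastereomers is useful. The enal ketyl can couple through its β-carbon or be deoxygenated to the alkene. The lactone and the aldehyde-bearing C7 centre are exposed to a strong reductant. The product has two undifferentiated secondary hydroxyls that must then take two different acyl groups.
- Comparison: it is the shortest way to the ring, but both the stereochemical and the acylation problems are left to chance. The chosen plan takes C8 from malate, sets C9 by chelation and has O8 and O9 under different ethers from the start, at the price of more steps.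

Key step: step 24

Remark: C10 (compounds 32–41), the benzylidene acetal carbon (21–29) and the lactol carbons (25, 46) are formed as epimeric mixtures; each centre is destroyed later, so the mixtures are carried on.

## Route

Step 1
Reactants: 1 3-bromopropan-1-ol
Product: 2 (3-bromopropoxy)(tert-butyl)dimethylsilane
Conditions: TBSCl, imidazole, CH2Cl2, 0 → 20 °C
Reagents that add atoms: tert-butyldimethylsilyl chloride, CC(C)(C)[Si](C)(C)Cl
Why: Imidazole-promoted silylation of a primary alcohol; the silyl ether is inert to magnesium and organocopper reagents.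

Step 2
Reactants: 2 (3-bromopropoxy)(tert-butyl)dimethylsilane, 3 propyne
Product: 7 (Z)-tert-butyl[(5-iodo-4-methylpent-4-en-1-yl)oxy]dimethylsilane, via Grignard reagent 4 (not isolated), via alkylcopper 5 (not isolated), via alkenylcopper 6 (not isolated)
Conditions: Mg, Et2O; CuBr·SMe2, Et2O/SMe2, −45 °C; propyne, −25 °C; I2, −78 → 0 °C
Reagents that add atoms: iodine, [I][I]
Why: syn-Carbocupration of a terminal alkyne puts the alkyl group on the internal carbon and copper on the terminal one on the same side; iodinolysis with retention gives the Z-iodide with iodine cis to the C3 chain, the C4=C5 geometry of the target.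

Step 3
Reactants: 7 (Z)-tert-butyl[(5-iodo-4-methylpent-4-en-1-yl)oxy]dimethylsilane
Product: 8 (Z)-5-iodo-4-methylpent-4-en-1-ol
Conditions: Bu4NF, THF, 0 °C
Reagents that add atoms: none
Why: Fluoride cleaves the primary silyl ether; the alkenyl iodide is inert.

Step 4
Reactants: 8 (Z)-5-iodo-4-methylpent-4-en-1-ol
Product: 9 (Z)-5-chloro-1-iodo-2-methylpent-1-ene
Conditions: NCS, PPh3, CH2Cl2, 0 → 20 °C
Reagents that add atoms: N-chlorosuccinimide, O=C1CCC(=O)N1Cl
Why: Appel-type chlorination (SN2 by chloride on the alkoxyphosphonium ion); a primary chloride survives iodine–lithium exchange at −78 °C and later serves as the C1 electrophile.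

Step 5
Reactants: 10 methyl glycolate
Product: 11 methyl 2-(triethylsilyloxy)acetate
Conditions: TESCl, imidazole, CH2Cl2, 0 °C
Reagents that add atoms: triethylsilyl chloride, CC[Si](CC)(CC)Cl
Why: Silylation; TES is chosen so that O10 can later be freed in the presence of TBS ethers.

Step 6
Reactants: 11 methyl 2-(triethylsilyloxy)acetate
Product: 13 1-methoxy-2-(triethylsilyloxy)-1-(trimethylsilyloxy)ethene (geometric mixture), via lithium enolate 12 (not isolated)
Conditions: LiN(SiMe3)2, THF, −78 °C; Me3SiCl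
Reagents that add atoms: chlorotrimethylsilane, C[Si](C)(C)Cl
Why: Low-temperature enolisation and O-silylation give the ketene silyl acetal used as glycolate enolate equivalent in the Mukaiyama aldol; its geometry does not matter because C10 ends trigonal.

Step 7
Reactants: 14 2-hydroxy-2-methylpropanoic acid
Product: 15 trimethylsilyl 2-methyl-2-(trimethylsilyloxy)propanoate
Conditions: Me3SiCl, pyridine, CH2Cl2, 20 °C
Reagents that add atoms: chlorotrimethylsilane, C[Si](C)(C)Cl
Why: Exhaustive silylation of the acid and the tertiary hydroxyl.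

Step 8
Reactants: 15 trimethylsilyl 2-methyl-2-(trimethylsilyloxy)propanoate
Product: 16 2-methyl-2-(trimethylsilyloxy)propanoyl chloride
Conditions: (COCl)2, DMF (cat.), CH2Cl2, 0 → 20 °C
Reagents that add atoms: oxalyl chloride, O=C(Cl)C(Cl)=O
Why: Oxalyl chloride with catalytic DMF converts a silyl ester directly into the acid chloride under neutral conditions, leaving the tertiary silyl ether in place.

Step 9
Reactants: 17 dimethyl (S)-malate
Product: 19 dimethyl (2S,3R)-2-hydroxy-3-(prop-2-en-1-yl)butanedioate, via dilithio dianion 18 (not isolated)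
Conditions: LiN(SiMe3)2 (2.1 equiv), THF, −78 → −20 °C; allyl bromide
Reagents that add atoms: allyl bromide, C=CCBr
Why: Fráter–Seebach alkylation: the chelated alkoxide enolate is alkylated anti to the alkoxide oxygen, so the malate carbinol (C8) sets C7.

Step 10
Reactants: 19 dimethyl (2S,3R)-2-hydroxy-3-(prop-2-en-1-yl)butanedioate
Product: 20 methyl (2R)-2-[(1S)-1,2-dihydroxyethyl]pent-4-enoate
Conditions: BH3·SMe2 (1.0 equiv), NaBH4 (5 mol %), THF, 0 → 20 °C; MeOH
Reagents that add atoms: none
Why: Hydroxyl-directed borane reduction: the alkoxyborane formed at O8 delivers hydride through a five-membered chelate to the adjacent ester only, with NaBH4 as catalyst; one equivalent of borane is consumed at the hydroxyl, which spares the alkene.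

Step 11
Reactants: 20 methyl (2R)-2-[(1S)-1,2-dihydroxyethyl]pent-4-enoate
Product: 21 methyl (2R)-2-[(4S)-2-(4-methoxyphenyl)-1,3-dioxolan-4-yl]pent-4-enoate (acetal epimers)
Conditions: 4-MeOC6H4CH(OMe)2, PPTS (cat.), CH2Cl2, 20 °C
Reagents that add atoms: 4-methoxybenzaldehyde dimethyl acetal, COc1ccc(C(OC)OC)cc1
Why: Acid-catalysed transacetalisation of the 1,2-diol; it stops O9 from lactonising onto the C6 ester and later supplies the PMB ether at O8.

Step 12
Reactants: 21 methyl (2R)-2-[(4S)-2-(4-methoxyphenyl)-1,3-dioxolan-4-yl]pent-4-enoate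
Product: 24 (3R)-3-[(4S)-2-(4-methoxyphenyl)-1,3-dioxolan-4-yl]oxolan-2-one, via aldehyde 22 (not isolated), via hydroxy ester 23 (not isolated)
Conditions: O3, CH2Cl2/MeOH, −78 °C (to first excess); NaBH4, −78 → 0 °C; PPTS (cat.), CH2Cl2, 20 °C
Reagents that add atoms: ozone, [O-][O+]=O
Why: Ozonolysis with reductive work-up shortens the allyl group to the C11–C12 hydroxyethyl arm and the γ-hydroxy ester closes (5-exo-trig) to the lactone, which activates C6 and masks O12; the terminal alkene reacts with ozone far faster than the anisyl ring at −78 °C.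

Step 13
Reactants: 24 (3R)-3-[(4S)-2-(4-methoxyphenyl)-1,3-dioxolan-4-yl]oxolan-2-one
Product: 25 (3R)-3-[(4S)-2-(4-methoxyphenyl)-1,3-dioxolan-4-yl]oxolan-2-ol (anomers)
Conditions: iBu2AlH (1.1 equiv), CH2Cl2, −78 °C
Reagents that add atoms: none
Why: Half-reduction of a γ-lactone stops at the lactol at −78 °C because the tetrahedral aluminium alkoxide is stable; the benzylidene acetal is not opened at this temperature.

Step 14
Reactants: 25 (3R)-3-[(4S)-2-(4-methoxyphenyl)-1,3-dioxolan-4-yl]oxolan-2-ol, 9 (Z)-5-chloro-1-iodo-2-methylpent-1-ene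
Product: 28 (3S,4R,5Z)-9-chloro-3-[(4S)-2-(4-methoxyphenyl)-1,3-dioxolan-4-yl]-6-methylnon-5-ene-1,4-diol, via alkenyllithium 26 (not isolated), via hydroxy aldehyde 27 (not isolated)
Conditions: 9 (2.5 equiv), tBuLi (5 equiv), Et2O, −78 °C; then 25, THF, −78 → −20 °C
Reagents that add atoms: none
Why: Iodine–lithium exchange gives the alkenyllithium with retention; the lithium lactolate opens to the aldehyde, to which the alkenyllithium adds anti to the large dioxolanyl group on C7 (Felkin–Anh), an approach reinforced by loose chelation of lithium between the C12 alkoxide and the carbonyl, giving the 6,7-syn (6R) alcohol.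

Step 15
Reactants: 28 (3S,4R,5Z)-9-chloro-3-[(4S)-2-(4-methoxyphenyl)-1,3-dioxolan-4-yl]-6-methylnon-5-ene-1,4-diol
Product: 29 1,4-bis-O-TBS ether of 28 (germacrane locants: O6-TBS; O12-TBS; 6R,7R,8S)
Conditions: TBSCl, imidazole, DMF, 40 °C
Reagents that add atoms: tert-butyldimethylsilyl chloride, CC(C)(C)[Si](C)(C)Cl
Why: Silylation of both hydroxyls in one operation; the pair is later released together for the lactonisation.

Step 16
Reactants: 29 1,4-bis-O-TBS ether of 28
Product: 30 (2S,3R,4R,5Z)-4-(TBS-oxy)-3-[2-(TBS-oxy)ethyl]-9-chloro-2-(PMB-oxy)-6-methylnon-5-en-1-ol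
Conditions: iBu2AlH (4 equiv), CH2Cl2, −78 → 0 °C
Reagents that add atoms: none
Why: Reductive acetal opening: aluminium binds the less hindered primary oxygen O9, that C–O bond breaks and hydride reduces the oxocarbenium ion, leaving PMB on the secondary O8 and freeing the C9 alcohol.

Step 17
Reactants: 30 (2S,3R,4R,5Z)-4-(TBS-oxy)-3-[2-(TBS-oxy)ethyl]-9-chloro-2-(PMB-oxy)-6-methylnon-5-en-1-ol
Product: 31 (2S,3R,4R,5Z)-4-(TBS-oxy)-3-[2-(TBS-oxy)ethyl]-9-chloro-2-(PMB-oxy)-6-methylnon-5-enal
Conditions: Dess–Martin periodinane, NaHCO3, CH2Cl2, 0 → 20 °C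
Reagents that add atoms: none
Why: Buffered Dess–Martin oxidation gives the α-alkoxy aldehyde without epimerising C8.

Step 18
Reactants: 31 (2S,3R,4R,5Z)-4-(TBS-oxy)-3-[2-(TBS-oxy)ethyl]-9-chloro-2-(PMB-oxy)-6-methylnon-5-enal, 13 1-methoxy-2-(triethylsilyloxy)-1-(trimethylsilyloxy)ethene
Product: 32 methyl (3R,4S,5R,6R,7Z)-6-(TBS-oxy)-5-[2-(TBS-oxy)ethyl]-11-chloro-3-hydroxy-4-(PMB-oxy)-8-methyl-2-(TES-oxy)undec-7-enoate (C2 epimers)
Conditions: MgBr2·OEt2 (3 equiv), CH2Cl2, −78 → −30 °C; aq. citric acid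
Reagents that add atoms: none
Why: Mukaiyama aldol under Cram chelate control: MgBr2 bridges the aldehyde oxygen and the O8 ether, and the ketene acetal attacks the face opposite the C7 substituent, giving the 8,9-syn (threo) pattern; the C10 configuration is irrelevant.

Step 19
Reactants: 32 methyl (3R,4S,5R,6R,7Z)-6-(TBS-oxy)-5-[2-(TBS-oxy)ethyl]-11-chloro-3-hydroxy-4-(PMB-oxy)-8-methyl-2-(TES-oxy)undec-7-enoate
Product: 33 methyl (3R,4S,5R,6R,7Z)-6-(TBS-oxy)-5-[2-(TBS-oxy)ethyl]-11-chloro-3-(MOM-oxy)-4-(PMB-oxy)-8-methyl-2-(TES-oxy)undec-7-enoate (C2 epimers)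
Conditions: MOMCl, iPr2NEt, CH2Cl2, 0 → 40 °C
Reagents that add atoms: chloromethyl methyl ether, COCCl
Why: Alkylation of the hindered β-hydroxyl under mildly basic conditions that avoid retro-aldol cleavage; the MOM ether is orthogonal to PMB and silyl groups and its alkoxide is a poor leaving group β to C10.

Step 20
Reactants: 33 methyl (3R,4S,5R,6R,7Z)-6-(TBS-oxy)-5-[2-(TBS-oxy)ethyl]-11-chloro-3-(MOM-oxy)-4-(PMB-oxy)-8-methyl-2-(TES-oxy)undec-7-enoate
Product: 34 methyl (3S,4S,5R,6R,7Z)-6-(TBS-oxy)-5-[2-(TBS-oxy)ethyl]-11-chloro-2-hydroxy-3-(MOM-oxy)-4-(PMB-oxy)-8-methylundec-7-enoate (C2 epimers)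
Conditions: HF·pyridine, pyridine, THF, 0 °C
Reagents that add atoms: none
Why: A TES ether is cleaved by buffered HF·pyridine much faster than primary or secondary TBS ethers.

Step 21
Reactants: 34 methyl (3S,4S,5R,6R,7Z)-6-(TBS-oxy)-5-[2-(TBS-oxy)ethyl]-11-chloro-2-hydroxy-3-(MOM-oxy)-4-(PMB-oxy)-8-methylundec-7-enoate
Product: 36 methyl (3R,4S,5R,6R,7Z)-2-(acetylsulfanyl)-6-(TBS-oxy)-5-[2-(TBS-oxy)ethyl]-11-chloro-3-(MOM-oxy)-4-(PMB-oxy)-8-methylundec-7-enoate (C2 epimers), via triflate 35 (not isolated)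
Conditions: Tf2O, 2,6-lutidine, CH2Cl2, −78 °C; then KSAc, DMF, −40 → 0 °C
Reagents that add atoms: potassium thioacetate, CC(=O)[S-].[K+]
Why: α-Triflyloxy esters undergo clean SN2 displacement by thiocarboxylates with inversion, the ester suppressing ionisation and neighbouring-group participation; the primary chloride does not react at this temperature.

Step 22
Reactants: 36 methyl (3R,4S,5R,6R,7Z)-2-(acetylsulfanyl)-6-(TBS-oxy)-5-[2-(TBS-oxy)ethyl]-11-chloro-3-(MOM-oxy)-4-(PMB-oxy)-8-methylundec-7-enoate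
Product: 38 eleven-membered cyclic sulfide (S between C1 and C10; 10-CO2Me; 9-OMOM; 8-OPMB; 7-CH2CH2OTBS; 6-OTBS; 4-methyl; 4Z; 6R,7R,8S,9R; C10 epimers), via thiol 37 (not isolated)
Conditions: Cs2CO3, NaI (cat.), MeOH/DMF (1:9), 0.002 M, slow addition, 45 °C, degassed
Reagents that add atoms: none
Why: Methanolysis frees the C10 thiol, whose thiolate displaces the primary chloride (through the iodide, Finkelstein exchange) in an 11-exo-tet closure at high dilution; thiolate alkylation is the standard entry to medium-ring sulfides and the long C–S bonds ease transannular strain.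

Step 23
Reactants: 38 eleven-membered cyclic sulfide
Product: 39 eleven-membered cyclic α-sulfonyl ester (the S,S-dioxide of 38; 6R,7R,8S,9R; C10 epimers)
Conditions: (NH4)6Mo7O24·4H2O (cat.), H2O2 (30 %), EtOH, 0 → 20 °C
Reagents that add atoms: hydrogen peroxide, OO
Why: Molybdate-catalysed peroxide oxidation takes a sulfide to the sulfone without epoxidising trisubstituted alkenes.

Step 24
Reactants: 39 eleven-membered cyclic α-sulfonyl ester
Product: 42 methyl cyclodeca-1(10),4-diene-10-carboxylate (C1=C10 cis in the ring with C2 cis to C9; 4Z; 9-OMOM; 8-OPMB; 7-CH2CH2OTBS; 6-OTBS; 6R,7R,8S,9S), via α-chloro sulfone 40 (not isolated), via episulfone 41 (not isolated)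
Conditions: C2Cl6, NaH, THF, 0 °C; then KOtBu, THF, −78 → 0 °C
Reagents that add atoms: none
Why: NaH deprotonates C10, the only position flanked by both the sulfonyl and the ester group, and the sodium salt is chlorinated by C2Cl6 as it forms, giving the α-chloro sulfone (both C10 epimers are equivalent from here). KOtBu then removes a proton from C1 on the other side of sulfur, and the C1 carbanion displaces chloride from C10 in a 1,3-elimination (3-exo-tet) that closes the thiirane dioxide and, with the same C1–C10 bond, the ten-membered carbocycle. Cheletropic loss of SO2 from the episulfone leaves the C1=C10 double bond, so the eleven-membered ring is contracted to the cyclodecadiene. This is the Ramberg–Bäcklund reaction in its ring-contraction form, the closest known cases being medium-ring α-halo sulfones and α-sulfonyl esters that give cycloalkenes and conjugated esters. No stereocentre is created, and C6–C9 are untouched because none of them is α to an acidifying group. The step needs the cis-in-ring alkene: the ten-membered ring, which already holds the cis C4=C5 bond, takes the trisubstituted alkene as its cis-in-ring isomer, and the episulfone can equilibrate at C1 under the base toward that less strained isomer. It also needs chlorine on C10 and the carbanion on C1: C1 has no β leaving group, whereas the only anion β to O9 is the weakly basic, doubly stabilised C10 anion, which is intercepted by C2Cl6 present from the start.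

Step 25
Reactants: 42 methyl cyclodeca-1(10),4-diene-10-carboxylate
Product: 43 C14 allylic alcohol (10-CH2OH; 1(10)Z,4Z; other groups as in 42; 6R,7R,8S,9S)
Conditions: iBu2AlH (2.5 equiv), CH2Cl2, −78 °C
Reagents that add atoms: none
Why: 1,2-Reduction of a conjugated ester to the allylic alcohol; ethers and silyl ethers are inert.

Step 26
Reactants: 43 C14 allylic alcohol
Product: 44 O14-TBDPS ether of 43
Conditions: TBDPSCl, imidazole, CH2Cl2, 0 → 20 °C
Reagents that add atoms: tert-butyldiphenylsilyl chloride, CC(C)(C)[Si](Cl)(c1ccccc1)c1ccccc1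
Why: Silylation of the primary allylic alcohol with a group that outlasts the removal of TBS, PMB and MOM groups.

Step 27
Reactants: 44 O14-TBDPS ether of 43
Product: 45 6,12-diol (6-OH; 7-CH2CH2OH; 8-OPMB; 9-OMOM; 14-OTBDPS; 6R,7S,8S,9S)
Conditions: HF·pyridine, pyridine, THF, 0 → 20 °C
Reagents that add atoms: none
Why: Buffered HF·pyridine removes the TBS ethers at O12 and O6 considerably faster than the primary TBDPS ether; MOM and PMB ethers are unaffected.

Step 28
Reactants: 45 6,12-diol
Product: 47 trans-fused 6,12-lactone (C11 as CH2; 8-OPMB; 9-OMOM; 14-OTBDPS; 6R,7S,8S,9S), via lactol 46 (not isolated)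
Conditions: TEMPO (20 mol %), PhI(OAc)2 (3 equiv), CH2Cl2, 20 °C
Reagents that add atoms: none
Why: Oxoammonium oxidation takes the primary alcohol to the aldehyde, which O6 traps as the lactol (5-exo-trig) and which is oxidised on to the γ-lactone; O8 is blocked so only the 6,12-lactone forms, and the trans fusion follows from the fixed C6 and C7 centres.

Step 29
Reactants: 47 trans-fused 6,12-lactone
Product: 51 α-methylene lactone (C11=C13; 8-OPMB; 9-OMOM; 14-OTBDPS; 6R,7S,8S,9S), via lithium enolate 48 (not isolated), via Mannich base 49 (not isolated), via ammonium iodide 50 (not isolated)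
Conditions: LiN(iPr)2, THF, −78 °C; CH2=NMe2+ I−, −78 → 0 °C; MeI, MeOH, 20 °C; NaHCO3 (aq.), EtOAc
Reagents that add atoms: N,N-dimethylmethyleneiminium iodide, C=[N+](C)C.[I-]
Why: Eschenmoser methylenation: the lactone enolate is aminomethylated by the iminium salt, and quaternisation followed by mild base eliminates trimethylamine to give the exo-methylene; no ester is yet present to compete for the base.

Step 30
Reactants: 51 α-methylene lactone
Product: 52 C8 alcohol (8-OH; 9-OMOM; 14-OTBDPS; 6R,7R,8S,9S)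
Conditions: DDQ, CH2Cl2/pH 7 buffer, 0 °C
Reagents that add atoms: none
Why: Oxidative PMB cleavage (benzylic hydride abstraction, hydrolysis of the oxocarbenium ion) under neutral conditions that leave the Michael acceptor, the MOM ether and the silyl ether alone.

Step 31
Reactants: 52 C8 alcohol
Product: 53 8-O-isobutyrate (9-OMOM; 14-OTBDPS; 6R,7S,8S,9S)
Conditions: (iPrCO)2O, Et3N, DMAP (cat.), CH2Cl2, 20 °C
Reagents that add atoms: isobutyric anhydride, CC(C)C(=O)OC(=O)C(C)C
Why: DMAP-catalysed acylation of a secondary alcohol.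

Step 32
Reactants: 53 8-O-isobutyrate
Product: 55 C9 alcohol (9-OH; 8-O-isobutyrate; 14-OTBDPS; 6R,7S,8S,9S), via bromomethyl ether 54 (not isolated)
Conditions: Me2BBr, CH2Cl2, −78 °C; NaHCO3 (aq.), THF, 0 °C
Reagents that add atoms: none
Why: Me2BBr cleaves MOM ethers at −78 °C by bromide attack on the activated acetal carbon, giving the bromomethyl ether, which hydrolyses on bicarbonate work-up; esters, the lactone and the TBDPS ether are inert at this temperature.

Step 33
Reactants: 55 C9 alcohol, 16 2-methyl-2-(trimethylsilyloxy)propanoyl chloride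
Product: 56 8-O-isobutyrate 9-O-[2-methyl-2-(TMS-oxy)propanoate] (14-OTBDPS; 6R,7S,8S,9S)
Conditions: DMAP, pyridine, CH2Cl2, 0 → 40 °C
Reagents that add atoms: none
Why: Acylation of the hindered allylic alcohol by an acid chloride with DMAP; the tertiary hydroxyl of the acyl group is masked as its silyl ether to prevent self-acylation.

Step 34
Reactants: 56 8-O-isobutyrate 9-O-[2-methyl-2-(TMS-oxy)propanoate]
Product: 57 target CNP0220567.2 (6R,7S,8S,9S; 1(10)Z,4Z)
Conditions: HF·pyridine, pyridine, THF, 0 → 20 °C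
Reagents that add atoms: none
Why: Fluoride-mediated desilylation under weakly acidic, non-nucleophilic conditions frees the C14 and tertiary hydroxyls without touching the esters or the α-methylene lactone.

## Compound list

1 | 3-bromopropan-1-ol | OCCCBr | starting material
2 | (3-bromopropoxy)(tert-butyl)dimethylsilane | CC(C)(C)[Si](C)(C)OCCCBr | intermediate
3 | propyne | CC#C | starting material
4 | [3-(TBS-oxy)propyl]magnesium bromide | CC(C)(C)[Si](C)(C)OCCC[Mg]Br | intermediate
5 | [3-(TBS-oxy)propyl]copper (MgBr2·SMe2 complex) | CC(C)(C)[Si](C)(C)OCCC[Cu] | intermediate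
6 | (Z)-[5-(TBS-oxy)-2-methylpent-1-en-1-yl]copper | [Cu]/C=C(/C)CCCO[Si](C)(C)C(C)(C)C | intermediate
7 | (Z)-tert-butyl[(5-iodo-4-methylpent-4-en-1-yl)oxy]dimethylsilane | I/C=C(/C)CCCO[Si](C)(C)C(C)(C)C | intermediate
8 | (Z)-5-iodo-4-methylpent-4-en-1-ol | I/C=C(/C)CCCO | intermediate
9 | (Z)-5-chloro-1-iodo-2-methylpent-1-ene | I/C=C(/C)CCCCl | intermediate
10 | methyl glycolate | COC(=O)CO | starting material
11 | methyl 2-(triethylsilyloxy)acetate | COC(=O)CO[Si](CC)(CC)CC | intermediate
12 | lithium enolate of 11 | COC(O[Li])=CO[Si](CC)(CC)CC | intermediate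
13 | 1-methoxy-2-(triethylsilyloxy)-1-(trimethylsilyloxy)ethene (geometric mixture) | COC(O[Si](C)(C)C)=CO[Si](CC)(CC)CC | intermediate
14 | 2-hydroxy-2-methylpropanoic acid | CC(C)(O)C(=O)O | starting material
15 | trimethylsilyl 2-methyl-2-(trimethylsilyloxy)propanoate | C[Si](C)(C)OC(=O)C(C)(C)O[Si](C)(C)C | intermediate
16 | 2-methyl-2-(trimethylsilyloxy)propanoyl chloride | C[Si](C)(C)OC(C)(C)C(Cl)=O | intermediate
17 | dimethyl (S)-malate | COC(=O)C[C@H](O)C(=O)OC | starting material
18 | dilithio alkoxide enolate of 17 | COC(=O)[C@@H](O[Li])C=C(OC)O[Li] | intermediate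
19 | dimethyl (2S,3R)-2-hydroxy-3-(prop-2-en-1-yl)butanedioate | COC(=O)[C@@H](O)[C@@H](CC=C)C(=O)OC | intermediate
20 | methyl (2R)-2-[(1S)-1,2-dihydroxyethyl]pent-4-enoate | OC[C@@H](O)[C@@H](CC=C)C(=O)OC | intermediate
21 | methyl (2R)-2-[(4S)-2-(4-methoxyphenyl)-1,3-dioxolan-4-yl]pent-4-enoate (acetal epimers) | COC(=O)[C@H](CC=C)[C@H]1COC(c2ccc(OC)cc2)O1 | intermediate
22 | methyl (2R)-2-[(4S)-2-(4-methoxyphenyl)-1,3-dioxolan-4-yl]-4-oxobutanoate | COC(=O)[C@H](CC=O)[C@H]1COC(c2ccc(OC)cc2)O1 | intermediate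
23 | methyl (2R)-4-hydroxy-2-[(4S)-2-(4-methoxyphenyl)-1,3-dioxolan-4-yl]butanoate | COC(=O)[C@H](CCO)[C@H]1COC(c2ccc(OC)cc2)O1 | intermediate
24 | (3R)-3-[(4S)-2-(4-methoxyphenyl)-1,3-dioxolan-4-yl]oxolan-2-one | O=C1OCC[C@@H]1[C@H]2COC(c3ccc(OC)cc3)O2 | intermediate
25 | (3R)-3-[(4S)-2-(4-methoxyphenyl)-1,3-dioxolan-4-yl]oxolan-2-ol (anomers) | OC1OCC[C@@H]1[C@H]2COC(c3ccc(OC)cc3)O2 | intermediate
26 | (Z)-(5-chloro-2-methylpent-1-en-1-yl)lithium | [Li]/C=C(/C)CCCCl | intermediate
27 | (2R)-4-hydroxy-2-[(4S)-2-(4-methoxyphenyl)-1,3-dioxolan-4-yl]butanal (as lithium alkoxide) | O=C[C@H](CCO)[C@H]1COC(c2ccc(OC)cc2)O1 | intermediate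
28 | (3S,4R,5Z)-9-chloro-3-[(4S)-2-(4-methoxyphenyl)-1,3-dioxolan-4-yl]-6-methylnon-5-ene-1,4-diol | OCC[C@@H]([C@H](O)/C=C(/C)CCCCl)[C@H]1COC(c2ccc(OC)cc2)O1 | intermediate
29 | 1,4-bis-O-TBS ether of 28 (6R,7R,8S) | CC(C)(C)[Si](C)(C)OCC[C@@H]([C@H](O[Si](C)(C)C(C)(C)C)/C=C(/C)CCCCl)[C@H]1COC(c2ccc(OC)cc2)O1 | intermediate
30 | (2S,3R,4R,5Z)-4-(TBS-oxy)-3-[2-(TBS-oxy)ethyl]-9-chloro-2-(PMB-oxy)-6-methylnon-5-en-1-ol | CC(C)(C)[Si](C)(C)OCC[C@@H]([C@H](O[Si](C)(C)C(C)(C)C)/C=C(/C)CCCCl)[C@H](OCc1ccc(OC)cc1)CO | intermediate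
31 | (2S,3R,4R,5Z)-4-(TBS-oxy)-3-[2-(TBS-oxy)ethyl]-9-chloro-2-(PMB-oxy)-6-methylnon-5-enal | CC(C)(C)[Si](C)(C)OCC[C@@H]([C@H](O[Si](C)(C)C(C)(C)C)/C=C(/C)CCCCl)[C@H](OCc1ccc(OC)cc1)C=O | intermediate
32 | methyl (3R,4S,5R,6R,7Z)-6-(TBS-oxy)-5-[2-(TBS-oxy)ethyl]-11-chloro-3-hydroxy-4-(PMB-oxy)-8-methyl-2-(TES-oxy)undec-7-enoate (C2 epimers) | CC(C)(C)[Si](C)(C)OCC[C@@H]([C@H](O[Si](C)(C)C(C)(C)C)/C=C(/C)CCCCl)[C@H](OCc1ccc(OC)cc1)[C@@H](O)C(O[Si](CC)(CC)CC)C(=O)OC | intermediate
33 | methyl (3R,4S,5R,6R,7Z)-6-(TBS-oxy)-5-[2-(TBS-oxy)ethyl]-11-chloro-3-(MOM-oxy)-4-(PMB-oxy)-8-methyl-2-(TES-oxy)undec-7-enoate (C2 epimers) | CC(C)(C)[Si](C)(C)OCC[C@@H]([C@H](O[Si](C)(C)C(C)(C)C)/C=C(/C)CCCCl)[C@H](OCc1ccc(OC)cc1)[C@@H](OCOC)C(O[Si](CC)(CC)CC)C(=O)OC | intermediate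
34 | methyl (3S,4S,5R,6R,7Z)-6-(TBS-oxy)-5-[2-(TBS-oxy)ethyl]-11-chloro-2-hydroxy-3-(MOM-oxy)-4-(PMB-oxy)-8-methylundec-7-enoate (C2 epimers) | CC(C)(C)[Si](C)(C)OCC[C@@H]([C@H](O[Si](C)(C)C(C)(C)C)/C=C(/C)CCCCl)[C@H](OCc1ccc(OC)cc1)[C@@H](OCOC)C(O)C(=O)OC | intermediate
35 | C2 triflate of 34 (C2 epimers) | CC(C)(C)[Si](C)(C)OCC[C@@H]([C@H](O[Si](C)(C)C(C)(C)C)/C=C(/C)CCCCl)[C@H](OCc1ccc(OC)cc1)[C@@H](OCOC)C(OS(=O)(=O)C(F)(F)F)C(=O)OC | intermediate
36 | methyl (3R,4S,5R,6R,7Z)-2-(acetylsulfanyl)-6-(TBS-oxy)-5-[2-(TBS-oxy)ethyl]-11-chloro-3-(MOM-oxy)-4-(PMB-oxy)-8-methylundec-7-enoate (C2 epimers) | CC(C)(C)[Si](C)(C)OCC[C@@H]([C@H](O[Si](C)(C)C(C)(C)C)/C=C(/C)CCCCl)[C@H](OCc1ccc(OC)cc1)[C@@H](OCOC)C(SC(C)=O)C(=O)OC | intermediate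
37 | 2-sulfanyl ester from 36 (C2 epimers) | CC(C)(C)[Si](C)(C)OCC[C@@H]([C@H](O[Si](C)(C)C(C)(C)C)/C=C(/C)CCCCl)[C@H](OCc1ccc(OC)cc1)[C@@H](OCOC)C(S)C(=O)OC | intermediate
38 | eleven-membered cyclic sulfide (S between C1 and C10; 10-CO2Me; 9-OMOM; 8-OPMB; 7-CH2CH2OTBS; 6-OTBS; 4Z; 6R,7R,8S,9R; C10 epimers) | [C@@H]1(O[Si](C)(C)C(C)(C)C)/C=C(/C)CCCSC(C(=O)OC)[C@H](OCOC)[C@@H](OCc2ccc(OC)cc2)[C@H]1CCO[Si](C)(C)C(C)(C)C | intermediate
39 | eleven-membered cyclic α-sulfonyl ester (S,S-dioxide of 38; C10 epimers) | [C@@H]1(O[Si](C)(C)C(C)(C)C)/C=C(/C)CCCS(=O)(=O)C(C(=O)OC)[C@H](OCOC)[C@@H](OCc2ccc(OC)cc2)[C@H]1CCO[Si](C)(C)C(C)(C)C | intermediate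
40 | C10-chloro derivative of 39 (C10 epimers) | [C@@H]1(O[Si](C)(C)C(C)(C)C)/C=C(/C)CCCS(=O)(=O)C(Cl)(C(=O)OC)[C@H](OCOC)[C@@H](OCc2ccc(OC)cc2)[C@H]1CCO[Si](C)(C)C(C)(C)C | intermediate
41 | episulfone (thiirane 1,1-dioxide across C1–C10 of the ten-membered ring) | [C@@H]1(O[Si](C)(C)C(C)(C)C)/C=C(/C)CCC2C(S2(=O)=O)(C(=O)OC)[C@H](OCOC)[C@@H](OCc3ccc(OC)cc3)[C@H]1CCO[Si](C)(C)C(C)(C)C | intermediate
42 | methyl cyclodeca-1(10),4-diene-10-carboxylate (C1=C10 cis in the ring; 4Z; 9-OMOM; 8-OPMB; 7-CH2CH2OTBS; 6-OTBS; 6R,7R,8S,9S) | [C@@H]1(O[Si](C)(C)C(C)(C)C)/C=C(/C)CC/C=C(/C(=O)OC)[C@H](OCOC)[C@@H](OCc2ccc(OC)cc2)[C@H]1CCO[Si](C)(C)C(C)(C)C | intermediate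
43 | C14 allylic alcohol from 42 (1(10)Z,4Z; 6R,7R,8S,9S) | [C@@H]1(O[Si](C)(C)C(C)(C)C)/C=C(/C)CC/C=C(/CO)[C@H](OCOC)[C@@H](OCc2ccc(OC)cc2)[C@H]1CCO[Si](C)(C)C(C)(C)C | intermediate
44 | O14-TBDPS ether of 43 | [C@@H]1(O[Si](C)(C)C(C)(C)C)/C=C(/C)CC/C=C(/CO[Si](c2ccccc2)(c3ccccc3)C(C)(C)C)[C@H](OCOC)[C@@H](OCc4ccc(OC)cc4)[C@H]1CCO[Si](C)(C)C(C)(C)C | intermediate
45 | 6,12-diol (8-OPMB; 9-OMOM; 14-OTBDPS; 6R,7S,8S,9S) | [C@@H]1(O)/C=C(/C)CC/C=C(/CO[Si](c2ccccc2)(c3ccccc3)C(C)(C)C)[C@H](OCOC)[C@@H](OCc4ccc(OC)cc4)[C@H]1CCO | intermediate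
46 | 6,12-lactol (C12 epimers) | C1C(O)O[C@@H]2/C=C(/C)CC/C=C(/CO[Si](c3ccccc3)(c4ccccc4)C(C)(C)C)[C@H](OCOC)[C@@H](OCc5ccc(OC)cc5)[C@@H]12 | intermediate
47 | trans-fused 6,12-lactone (8-OPMB; 9-OMOM; 14-OTBDPS; 6R,7S,8S,9S) | C1C(=O)O[C@@H]2/C=C(/C)CC/C=C(/CO[Si](c3ccccc3)(c4ccccc4)C(C)(C)C)[C@H](OCOC)[C@@H](OCc5ccc(OC)cc5)[C@@H]12 | intermediate
48 | lithium enolate of 47 | C1=C(O[Li])O[C@@H]2/C=C(/C)CC/C=C(/CO[Si](c3ccccc3)(c4ccccc4)C(C)(C)C)[C@H](OCOC)[C@@H](OCc5ccc(OC)cc5)[C@@H]12 | intermediate
49 | 11-(dimethylaminomethyl) lactone (C11 epimers) | CN(C)CC1C(=O)O[C@@H]2/C=C(/C)CC/C=C(/CO[Si](c3ccccc3)(c4ccccc4)C(C)(C)C)[C@H](OCOC)[C@@H](OCc5ccc(OC)cc5)[C@@H]12 | intermediate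
50 | 11-(trimethylammoniomethyl) lactone iodide | C[N+](C)(C)CC1C(=O)O[C@@H]2/C=C(/C)CC/C=C(/CO[Si](c3ccccc3)(c4ccccc4)C(C)(C)C)[C@H](OCOC)[C@@H](OCc5ccc(OC)cc5)[C@@H]12.[I-] | intermediate
51 | α-methylene lactone (8-OPMB; 9-OMOM; 14-OTBDPS; 6R,7S,8S,9S) | C=C1C(=O)O[C@@H]2/C=C(/C)CC/C=C(/CO[Si](c3ccccc3)(c4ccccc4)C(C)(C)C)[C@H](OCOC)[C@@H](OCc5ccc(OC)cc5)[C@@H]12 | intermediate
52 | C8 alcohol (9-OMOM; 14-OTBDPS; 6R,7R,8S,9S) | C=C1C(=O)O[C@@H]2/C=C(/C)CC/C=C(/CO[Si](c3ccccc3)(c4ccccc4)C(C)(C)C)[C@H](OCOC)[C@@H](O)[C@@H]12 | intermediate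
53 | 8-O-isobutyrate (9-OMOM; 14-OTBDPS; 6R,7S,8S,9S) | C=C1C(=O)O[C@@H]2/C=C(/C)CC/C=C(/CO[Si](c3ccccc3)(c4ccccc4)C(C)(C)C)[C@H](OCOC)[C@@H](OC(=O)C(C)C)[C@@H]12 | intermediate
54 | 9-O-bromomethyl ether of the 8-O-isobutyrate | C=C1C(=O)O[C@@H]2/C=C(/C)CC/C=C(/CO[Si](c3ccccc3)(c4ccccc4)C(C)(C)C)[C@H](OCBr)[C@@H](OC(=O)C(C)C)[C@@H]12 | intermediate
55 | C9 alcohol (8-O-isobutyrate; 14-OTBDPS; 6R,7S,8S,9S) | C=C1C(=O)O[C@@H]2/C=C(/C)CC/C=C(/CO[Si](c3ccccc3)(c4ccccc4)C(C)(C)C)[C@H](O)[C@@H](OC(=O)C(C)C)[C@@H]12 | intermediate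
56 | 8-O-isobutyrate 9-O-[2-methyl-2-(TMS-oxy)propanoate] (14-OTBDPS; 6R,7S,8S,9S) | C=C1C(=O)O[C@@H]2/C=C(/C)CC/C=C(/CO[Si](c3ccccc3)(c4ccccc4)C(C)(C)C)[C@H](OC(=O)C(C)(C)O[Si](C)(C)C)[C@@H](OC(=O)C(C)C)[C@@H]12 | intermediate
57 | CNP0220567.2 (6R,7S,8S,9S; 1(10)Z,4Z) | C=C1C(=O)O[C@@H]2/C=C(/C)CC/C=C(/CO)[C@H](OC(=O)C(C)(C)O)[C@@H](OC(=O)C(C)C)[C@@H]12 | target

## Step count and least certain steps

Total: 34 steps. Longest linear sequence: 26 steps (steps 9–34, from dimethyl (S)-malate 17).

**Step 24 (key step).** Three processes could divert it: loss of the O9 alkoxy group from the C10 anion before chlorine transfer (E1cB), attack of alkoxide on the ester carbonyl with loss of the methoxycarbonyl group, and extrusion through the more strained episulfone to give some trans-in-ring alkene. The fallback avoids any C10 carbanion by bringing the halogen in at the sulfoxide level. Sulfide 38 is oxidised with NaIO4 to the sulfoxide F1. NCS with K2CO3 chlorinates F1 at the ester-activated carbon through the chlorosulfoxonium ion to give the α-chloro sulfoxide F2. Molybdate-catalysed H2O2 oxidation then gives α-chloro sulfone 40, now isolated, and a hindered base (KOtBu or KN(SiMe3)2) effects the same 1,3-elimination and extrusion, returning to the route at 42.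

**Step 14.** Facial selectivity in the addition to aldehyde 27 may be poor, because Felkin–Anh control by a branched but remote dioxolanyl group is only moderate and a β-oxygen chelate would favour the other face. The fallback puts C6 under reagent control. Lactone 24 is opened with MeNH(OMe)·HCl and iPrMgCl to the hydroxy N-methoxy-N-methylamide F3, which is silylated to the TBS ether F4. Alkenyllithium 26 adds once to give the Z-enone F5. Corey–Bakshi–Shibata reduction with BH3·SMe2 and the (R)-2-methyl-oxazaborolidine, the enantiomer that places the alkenyl group in the large-substituent position, gives the 6R alcohol F6. Silylation of O6 returns to 29.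

**Step 22.** Oligomerisation or disulfide formation may outrun closure of the eleven-membered ring, since the nucleophile is a hindered secondary thiolate and the electrophile an unactivated chloride. The fallback closes the other C–S bond. In hydroxy ester 34 the C1 chloride is exchanged for thioacetate (KSAc, NaI, DMF) to give F7, and the C10 hydroxyl is mesylated (MsCl, Et3N) to give F8. Cs2CO3 in MeOH/DMF at high dilution then releases the unhindered primary thiolate, which displaces the ester-activated mesylate and returns to sulfide 38.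

**Step 10.** Hydroboration of the terminal alkene by free borane may compete with the directed ester reduction, and the diol may lactonise before it is protected. The fallback removes the alkene first. Ozonolysis of 19 with NaBH4 work-up at −78 °C and acid-catalysed lactonisation gives methyl (2S)-2-hydroxy-2-[(3R)-2-oxooxolan-3-yl]acetate F9. The directed borane reduction of its α-hydroxy ester gives (3R)-3-[(1S)-1,2-dihydroxyethyl]oxolan-2-one F10, and acetalisation with 4-methoxybenzaldehyde dimethyl acetal returns to 24.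

**Step 32.** Once O9 is free beside the O8 isobutyrate, a 1,2-acyl shift or Lewis-acid ionisation of the allylic C9–O bond may scramble the two positions. The fallback reverses the order of the two acylations. In 51 the MOM group is cleaved first with Me2BBr at −78 °C, while O8 is still a PMB ether, to give the C9 alcohol F11. Acylation with 16 gives F12. DDQ then frees O8 as F13 beside the bulky tertiary ester, which migrates far less readily, and isobutyrylation returns to 56.

## Further compounds

F1 | step 24 | sulfoxide of cyclic sulfide 38 (S and C10 epimers) | [C@@H]1(O[Si](C)(C)C(C)(C)C)/C=C(/C)CCCS(=O)C(C(=O)OC)[C@H](OCOC)[C@@H](OCc2ccc(OC)cc2)[C@H]1CCO[Si](C)(C)C(C)(C)C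
F2 | step 24 | C10-chloro sulfoxide from F1 | [C@@H]1(O[Si](C)(C)C(C)(C)C)/C=C(/C)CCCS(=O)C(Cl)(C(=O)OC)[C@H](OCOC)[C@@H](OCc2ccc(OC)cc2)[C@H]1CCO[Si](C)(C)C(C)(C)C
F3 | step 14 | (2R)-4-hydroxy-N-methoxy-2-[(4S)-2-(4-methoxyphenyl)-1,3-dioxolan-4-yl]-N-methylbutanamide | CON(C)C(=O)[C@H](CCO)[C@H]1COC(c2ccc(OC)cc2)O1
F4 | step 14 | O-TBS ether of F3 | CON(C)C(=O)[C@H](CCO[Si](C)(C)C(C)(C)C)[C@H]1COC(c2ccc(OC)cc2)O1
F5 | step 14 | Z-enone (C6 ketone; O12-TBS; C1 chloride) | O=C(/C=C(/C)CCCCl)[C@H](CCO[Si](C)(C)C(C)(C)C)[C@H]1COC(c2ccc(OC)cc2)O1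
F6 | step 14 | 6R allylic alcohol (O12-TBS) | O[C@H](/C=C(/C)CCCCl)[C@H](CCO[Si](C)(C)C(C)(C)C)[C@H]1COC(c2ccc(OC)cc2)O1
F7 | step 22 | C1 thioacetate of hydroxy ester 34 | CC(C)(C)[Si](C)(C)OCC[C@@H]([C@H](O[Si](C)(C)C(C)(C)C)/C=C(/C)CCCSC(C)=O)[C@H](OCc1ccc(OC)cc1)[C@@H](OCOC)C(O)C(=O)OC
F8 | step 22 | C10 mesylate of F7 | CC(C)(C)[Si](C)(C)OCC[C@@H]([C@H](O[Si](C)(C)C(C)(C)C)/C=C(/C)CCCSC(C)=O)[C@H](OCc1ccc(OC)cc1)[C@@H](OCOC)C(OS(C)(=O)=O)C(=O)OC
F9 | step 10 | methyl (2S)-2-hydroxy-2-[(3R)-2-oxooxolan-3-yl]acetate | COC(=O)[C@@H](O)[C@H]1CCOC1=O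
F10 | step 10 | (3R)-3-[(1S)-1,2-dihydroxyethyl]oxolan-2-one | OC[C@@H](O)[C@H]1CCOC1=O
F11 | step 32 | C9 alcohol of the α-methylene lactone (8-OPMB; 14-OTBDPS) | C=C1C(=O)O[C@@H]2/C=C(/C)CC/C=C(/CO[Si](c3ccccc3)(c4ccccc4)C(C)(C)C)[C@H](O)[C@@H](OCc5ccc(OC)cc5)[C@@H]12
F12 | step 32 | 9-O-[2-methyl-2-(TMS-oxy)propanoate] of F11 | C=C1C(=O)O[C@@H]2/C=C(/C)CC/C=C(/CO[Si](c3ccccc3)(c4ccccc4)C(C)(C)C)[C@H](OC(=O)C(C)(C)O[Si](C)(C)C)[C@@H](OCc5ccc(OC)cc5)[C@@H]12
F13 | step 32 | C8 alcohol from F12 | C=C1C(=O)O[C@@H]2/C=C(/C)CC/C=C(/CO[Si](c3ccccc3)(c4ccccc4)C(C)(C)C)[C@H](OC(=O)C(C)(C)O[Si](C)(C)C)[C@@H](O)[C@@H]12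
A1 | alternative 1 | bis-silyl ether of the target (O14-TBS; tertiary O-TES) | C=C1C(=O)O[C@@H]2/C=C(/C)CC/C=C(/CO[Si](C)(C)C(C)(C)C)[C@H](OC(=O)C(C)(C)O[Si](CC)(CC)CC)[C@@H](OC(=O)C(C)C)[C@@H]12
A2 | alternative 1 | 7-ethynyl-6-hydroxy cyclodecadiene diester (precursor of A1) | C#C[C@H]1[C@H](O)/C=C(/C)CC/C=C(/CO[Si](C)(C)C(C)(C)C)[C@H](OC(=O)C(C)(C)O[Si](CC)(CC)CC)[C@H]1OC(=O)C(C)C
A3 | alternative 2 | trans-lactone-fused ten-membered ring (C11 as CH2; 8,9-acetonide; O14-TBS) | C1C(=O)O[C@@H]2/C=C(/C)CC/C=C(/CO[Si](C)(C)C(C)(C)C)[C@@H]3OC(C)(C)O[C@H]3[C@@H]12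
A4 | alternative 2 | open-chain Z-alkenyl iodide with C6 aldehyde and C12 methyl ester (precursor of A3) | I/C=C(/C)CC/C=C(/CO[Si](C)(C)C(C)(C)C)[C@@H]1OC(C)(C)O[C@H]1[C@@H](CC(=O)OC)C=O
A5 | alternative 3 | ten-membered 8,9-diol fused to the saturated lactone (O14-TBS) | C1C(=O)O[C@@H]2/C=C(/C)CC/C=C(/CO[Si](C)(C)C(C)(C)C)[C@H](O)[C@@H](O)[C@@H]12
A6 | alternative 3 | lactone dialdehyde (C8 aldehyde; C9 enal; precursor of A5) | O=C[C@H]1CC(=O)O[C@@H]1/C=C(/C)CC/C=C(/CO[Si](C)(C)C(C)(C)C)C=O
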